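**Retrosynthetic overview** (spiro[5.5]undecane numbering: ring B = C1–C5, spiro carbon C6, ring A = C7–C11)
1. Target 21 ⇐ α-bromo ketone 20 by axial methyl addition at C3; 20 ⇐ spiro β-keto ester 15 (C7 ketone → methylidene, C2 ester → equatorial bromine).
2. Key disconnection of ring B at C2–C3 and C5–C6: 15 ⇐ acryloyl chloride (C3 = acyl carbon, C5 = β-carbon) + bis-silyl keto ester 12, a [3+3] union of a 1,3-bis-electrophile with a 1,3-C,C-bis-nucleophile.
3. Enabling feature: the ring A carbonyl carbon C7 and an ester carbon on C2 are 1,5-related through C6–C1–C2, so C6 and C2 are both carbonyl α-carbons and can be unmasked as silyl enol ethers of different nucleophilicity; the C11 gem-dimethyl group and the C10 bromine fix the face of attack at C6.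
4. 12 ⇐ α-methylene ketone 8 + tert-butyl acetate; ring A of 8 ⇐ enantiospecific bromonium cyclization of β-keto ester 5, whose C–Br centre comes from enantioselective bromochlorination of prenol.
5. Order of ring formation: ring A (step 4), then ring B (step 9).

Key step: step 9

Assumption: the chiral Schiff base ligand of step 1 is used in the enantiomeric form that gives (S)-2; β-keto esters 15 and 16 are written as enol tautomers, and centres that are epimerizable or destroyed later (C1 of 6 and 7, C2 of 14 and 17–19) are left unspecified.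

Step 1
Reactants: 1 3-methylbut-2-en-1-ol (prenol)
Product: 2 (2S)-2-bromo-3-chloro-3-methylbutan-1-ol
Conditions: NBS, ClTi(OiPr)3 (1.1 equiv), (S)-2-[(3,5-di-tert-butyl-2-hydroxybenzylidene)amino]-3,3-dimethyl-1,1-diphenylbutan-1-ol or its enantiomer (20 mol%), hexanes, −20 °C
Reagents that add atoms: N-bromosuccinimide O=C1CCC(=O)N1Br; chlorotitanium triisopropoxide CC(C)O[Ti](Cl)(OC(C)C)OC(C)C
Why: Titanium-mediated catalytic enantioselective bromochlorination of an allylic alcohol, in which the ligand-bound titanium alkoxide of 1 directs bromonium formation to one alkene face and delivers chloride to the distal tertiary carbon, so the ligand sets C2 as S.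

Step 2
Reactants: 2 (2S)-2-bromo-3-chloro-3-methylbutan-1-ol
Product: 3 (2S)-2-bromo-3-chloro-3-methylbutyl trifluoromethanesulfonate
Conditions: Tf2O, 2,6-lutidine, CH2Cl2, −78 °C; used directly
Reagents that add atoms: trifluoromethanesulfonic anhydride O=S(=O)(OS(=O)(=O)C(F)(F)F)C(F)(F)F
Why: Triflate formation at the primary alcohol gives a leaving group reactive enough for carbanion alkylation at low temperature, and the C2 stereocentre is not touched.

Step 3
Reactants: 3 (2S)-2-bromo-3-chloro-3-methylbutyl trifluoromethanesulfonate; 4 prop-2-en-1-yl 3-oxobutanoate (allyl acetoacetate)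
Product: 5 prop-2-en-1-yl (6S)-6-bromo-7-chloro-7-methyl-3-oxooctanoate
Conditions: 4, NaH then n-BuLi, THF, 0 °C; 3, −78 → 0 °C; AcOH quench
Reagents that add atoms: none
Why: γ-Alkylation of an acetoacetate dianion (SN2 of the terminal carbanion at the primary triflate) extends the chain without touching the bromine-bearing stereocentre or the tertiary chloride.

Step 4
Reactants: 5 prop-2-en-1-yl (6S)-6-bromo-7-chloro-7-methyl-3-oxooctanoate
Product: 6 prop-2-en-1-yl (3S)-3-bromo-2,2-dimethyl-6-oxocyclohexane-1-carboxylate (C1 epimers and enol)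
Conditions: (CF3)2CHOH, 0 → 25 °C
Reagents that add atoms: none
Why: Solvolytic bromonium-ion cyclization: the tertiary chloride ionizes with anchimeric assistance by bromine, and the configurationally defined bromonium ion is opened at its tertiary carbon by the β-keto ester enol carbon (6-endo closure of ring A), so the C–Br centre stays S while the new C1 centre is inconsequential because step 5 removes it.

Step 5
Reactants: 6 prop-2-en-1-yl (3S)-3-bromo-2,2-dimethyl-6-oxocyclohexane-1-carboxylate
Product: 8 (4S)-4-bromo-3,3-dimethyl-2-methylidenecyclohexan-1-one, via β-keto acid 7 (not isolated)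
Conditions: Pd(PPh3)4 (3 mol%), Et2NH (3 equiv), THF, 0 °C; then 37% aq. CH2O, 0 → 25 °C
Reagents that add atoms: formaldehyde C=O
Why: Tsuji–Trost deallylation by zerovalent palladium (diethylamine as allyl acceptor) frees the β-keto acid, which undergoes a decarboxylative Mannich reaction and amine elimination to place the methylidene group only at the former carboxyl-bearing carbon; no stereocentre is formed.

Step 6
Reactants: 9 tert-butyl acetate
Product: 10 tert-butyl[(1-tert-butoxyethenyl)oxy]dimethylsilane
Conditions: LiN(iPr)2, THF, −78 °C; TBSCl, DMPU, −78 → 25 °C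
Reagents that add atoms: tert-butyldimethylsilyl chloride CC(C)(C)[Si](C)(C)Cl
Why: Ester enolization and O-silylation is the standard ketene silyl acetal preparation; no stereocentre is involved.

Step 7
Reactants: 8 (4S)-4-bromo-3,3-dimethyl-2-methylidenecyclohexan-1-one; 10 tert-butyl[(1-tert-butoxyethenyl)oxy]dimethylsilane
Product: 11 tert-butyl 3-[(5S)-5-bromo-2-(tert-butyldimethylsilyloxy)-6,6-dimethylcyclohex-1-en-1-yl]propanoate
Conditions: 10 (1.3 equiv), MeCN, 40 °C, no catalyst
Reagents that add atoms: none
Why: Mukaiyama–Michael addition with silyl transfer: the ketene silyl acetal adds to the unhindered exocyclic β-carbon of the s-cis enone and the silyl group passes to the enolate oxygen, which fixes the ring A enol double bond regiospecifically toward the future spiro carbon; no stereocentre is formed.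

Step 8
Reactants: 11 tert-butyl 3-[(5S)-5-bromo-2-(tert-butyldimethylsilyloxy)-6,6-dimethylcyclohex-1-en-1-yl]propanoate
Product: 12 tert-butyl{[1-tert-butoxy-3-[(5S)-5-bromo-2-(tert-butyldimethylsilyloxy)-6,6-dimethylcyclohex-1-en-1-yl]prop-1-en-1-yl]oxy}dimethylsilane (E/Z mixture)
Conditions: LiN(iPr)2, THF, −78 °C; TBSCl, DMPU; non-aqueous work-up, used crude
Reagents that add atoms: tert-butyldimethylsilyl chloride CC(C)(C)[Si](C)(C)Cl
Why: Kinetic ester enolization and O-silylation turns the second α-carbon into a ketene silyl acetal far more nucleophilic than the hindered ring enol ether, while the enol ether and the neopentyl-type bromide are inert to the amide base at −78 °C; the enol geometry is immaterial.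

Step 9
Reactants: 12 tert-butyl{[1-tert-butoxy-3-[(5S)-5-bromo-2-(tert-butyldimethylsilyloxy)-6,6-dimethylcyclohex-1-en-1-yl]prop-1-en-1-yl]oxy}dimethylsilane; 13 prop-2-enoyl chloride (acryloyl chloride)
Product: 15 tert-butyl (6S,10S)-10-bromo-3-hydroxy-11,11-dimethyl-7-oxospiro[5.5]undec-2-ene-2-carboxylate, via vinyl β-keto ester 14 (not isolated)
Conditions: 13 (1.05 equiv), Sc(OTf)3 (10 mol%), 4 Å MS, CH2Cl2, −78 → 0 °C; 1 M HCl work-up
Reagents that add atoms: none
Why: Proposed new method: acryloyl chloride acts as a 1,3-bis-electrophile toward the 1,3-C,C-bis-nucleophile 12: the ketene silyl acetal carbon is acylated at the acid chloride carbonyl (C2–C3 bond, loss of TBSCl) to give the chelating vinyl β-keto ester 14, and Sc(OTf)3 then activates this enone for intramolecular Mukaiyama–Michael attack of the ring A silyl enol ether carbon on the terminal CH2 (C5–C6 bond). The closest known reaction types are the C-acylation of ketene silyl acetals by acid chlorides, Lewis acid-mediated [3+3] cyclizations of bis(silyl enol ethers) with 1,3-dielectrophiles, and Mukaiyama–Michael additions of tetrasubstituted silyl enol ethers that create vicinal quaternary centres. Ring B closes by a 6-endo-trig conjugate addition through a chair-like transition state, with the enol ether double bond outside the new ring. The spiro centre C6 is set by ring A: the enol ether carbon is attacked anti to the pseudoaxial methyl group on the neighbouring C11 in the half-chair that keeps the C10 bromine equatorial, so the new C5 arm ends up trans to bromine; the ester-bearing C2 is not controlled and need not be, since it is enolized and loses the ester in step 11. The step needs chemoselectivity between the two silyl nucleophiles, which the much higher nucleophilicity of the ketene silyl acetal over the hindered tetrasubstituted enol ether secures, and closing the congested C5–C6 bond intramolecularly avoids an intermolecular union next to the quaternary C11.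

Step 10
Reactants: 15 tert-butyl (6S,10S)-10-bromo-3-hydroxy-11,11-dimethyl-7-oxospiro[5.5]undec-2-ene-2-carboxylate
Product: 16 tert-butyl (6R,10S)-10-bromo-3-hydroxy-11,11-dimethyl-7-methylidenespiro[5.5]undec-2-ene-2-carboxylate
Conditions: Cp2Ti(μ-CH2)(μ-Cl)AlMe2 (2.5 equiv), pyridine (cat.), THF–toluene, −40 → 0 °C
Reagents that add atoms: Tebbe reagent Cp2Ti(μ-CH2)(μ-Cl)AlMe2 C[Al-]1(C)C[Ti](C2C=CC=C2)(C2C=CC=C2)[Cl+]1
Why: Tebbe methylenation is non-basic and suited to hindered, enolizable ketones; the first equivalent is consumed by the acidic enol and turns the ring B β-keto ester into an unreactive metal enolate, so only the C7 ketone is converted, and no stereocentre changes (the C6 descriptor changes by priority only).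

Step 11
Reactants: 16 tert-butyl (6R,10S)-10-bromo-3-hydroxy-11,11-dimethyl-7-methylidenespiro[5.5]undec-2-ene-2-carboxylate
Product: 20 (2R,6R,10S)-2,10-dibromo-11,11-dimethyl-7-methylidenespiro[5.5]undecan-3-one, via bromo β-keto ester 17 (not isolated), via silyl ester 18 (not isolated), via bromo β-keto acid 19 (not isolated)
Conditions: NBS (1.0 equiv), CH2Cl2, 0 °C; TMSOTf, 2,6-lutidine, 0 °C; then H2O–THF, 40 °C
Reagents that add atoms: N-bromosuccinimide O=C1CCC(=O)N1Br
Why: Enol bromination of the β-keto ester at C2, buffered silyl triflate cleavage of the tert-butyl ester (which spares the exocyclic alkene) and decarboxylation of the β-keto acid place bromine regiospecifically on the C1–C2 arm, and the epimerizable C2 centre then settles under thermodynamic control with bromine equatorial (an axial bromine would be syn-axial to the C7 arm on C6), that is cis to the C11 arm as required.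

Step 12
Reactants: 20 (2R,6R,10S)-2,10-dibromo-11,11-dimethyl-7-methylidenespiro[5.5]undecan-3-one
Product: 21 (2R,3R,6R,10S)-2,10-dibromo-3,11,11-trimethyl-7-methylidenespiro[5.5]undecan-3-ol
Conditions: MeAl(OAr)2 (Ar = 2,6-di-tert-butyl-4-methylphenyl; 3 equiv, from AlMe3 and ArOH), toluene, −78 °C; MeMgBr (1.5 equiv), −78 °C
Reagents that add atoms: methylmagnesium bromide C[Mg]Br
Why: Lewis acid-controlled Grignard addition to a cyclohexanone: the bulky aluminium bis(aryloxide) binds the carbonyl oxygen on the equatorial side, so MeMgBr should attack C3 axially to give axial methyl and equatorial hydroxyl trans to the equatorial bromine in the chair that keeps the C11 arm equatorial, and the diequatorial bromohydrin alkoxide cannot close to an epoxide.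

**Compound list**
1 | 3-methylbut-2-en-1-ol (prenol) | CC(C)=CCO | starting material
2 | (2S)-2-bromo-3-chloro-3-methylbutan-1-ol | OC[C@H](Br)C(C)(C)Cl | intermediate
3 | (2S)-2-bromo-3-chloro-3-methylbutyl trifluoromethanesulfonate | O=S(=O)(OC[C@H](Br)C(C)(C)Cl)C(F)(F)F | intermediate
4 | prop-2-en-1-yl 3-oxobutanoate (allyl acetoacetate) | CC(=O)CC(=O)OCC=C | starting material
5 | prop-2-en-1-yl (6S)-6-bromo-7-chloro-7-methyl-3-oxooctanoate | C=CCOC(=O)CC(=O)CC[C@H](Br)C(C)(C)Cl | intermediate
6 | prop-2-en-1-yl (3S)-3-bromo-2,2-dimethyl-6-oxocyclohexane-1-carboxylate (C1 epimers) | C=CCOC(=O)C1C(=O)CC[C@H](Br)C1(C)C | intermediate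
7 | (3S)-3-bromo-2,2-dimethyl-6-oxocyclohexane-1-carboxylic acid (C1 epimers) | OC(=O)C1C(=O)CC[C@H](Br)C1(C)C | intermediate (not isolated)
8 | (4S)-4-bromo-3,3-dimethyl-2-methylidenecyclohexan-1-one | C=C1C(=O)CC[C@H](Br)C1(C)C | intermediate
9 | tert-butyl acetate | CC(=O)OC(C)(C)C | starting material
10 | tert-butyl[(1-tert-butoxyethenyl)oxy]dimethylsilane | C=C(OC(C)(C)C)O[Si](C)(C)C(C)(C)C | intermediate
11 | tert-butyl 3-[(5S)-5-bromo-2-(tert-butyldimethylsilyloxy)-6,6-dimethylcyclohex-1-en-1-yl]propanoate | CC(C)(C)OC(=O)CCC1=C(O[Si](C)(C)C(C)(C)C)CC[C@H](Br)C1(C)C | intermediate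
12 | tert-butyl{[1-tert-butoxy-3-[(5S)-5-bromo-2-(tert-butyldimethylsilyloxy)-6,6-dimethylcyclohex-1-en-1-yl]prop-1-en-1-yl]oxy}dimethylsilane (E/Z mixture) | CC(C)(C)OC(O[Si](C)(C)C(C)(C)C)=CCC1=C(O[Si](C)(C)C(C)(C)C)CC[C@H](Br)C1(C)C | intermediate
13 | prop-2-enoyl chloride (acryloyl chloride) | C=CC(=O)Cl | starting material
14 | tert-butyl 2-{[(5S)-5-bromo-2-(tert-butyldimethylsilyloxy)-6,6-dimethylcyclohex-1-en-1-yl]methyl}-3-oxopent-4-enoate (C2 epimers) | C=CC(=O)C(C(=O)OC(C)(C)C)CC1=C(O[Si](C)(C)C(C)(C)C)CC[C@H](Br)C1(C)C | intermediate (not isolated)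
15 | tert-butyl (6S,10S)-10-bromo-3-hydroxy-11,11-dimethyl-7-oxospiro[5.5]undec-2-ene-2-carboxylate (enol form) | O=C1CC[C@H](Br)C(C)(C)[C@@]12CCC(O)=C(C(=O)OC(C)(C)C)C2 | intermediate
16 | tert-butyl (6R,10S)-10-bromo-3-hydroxy-11,11-dimethyl-7-methylidenespiro[5.5]undec-2-ene-2-carboxylate (enol form) | C=C1CC[C@H](Br)C(C)(C)[C@@]12CCC(O)=C(C(=O)OC(C)(C)C)C2 | intermediate
17 | tert-butyl (6R,10S)-2,10-dibromo-11,11-dimethyl-7-methylidene-3-oxospiro[5.5]undecane-2-carboxylate (C2 epimers) | C=C1CC[C@H](Br)C(C)(C)[C@@]12CCC(=O)C(Br)(C(=O)OC(C)(C)C)C2 | intermediate (not isolated)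
18 | trimethylsilyl (6R,10S)-2,10-dibromo-11,11-dimethyl-7-methylidene-3-oxospiro[5.5]undecane-2-carboxylate (C2 epimers) | C=C1CC[C@H](Br)C(C)(C)[C@@]12CCC(=O)C(Br)(C(=O)O[Si](C)(C)C)C2 | intermediate (not isolated)
19 | (6R,10S)-2,10-dibromo-11,11-dimethyl-7-methylidene-3-oxospiro[5.5]undecane-2-carboxylic acid (C2 epimers) | C=C1CC[C@H](Br)C(C)(C)[C@@]12CCC(=O)C(Br)(C(=O)O)C2 | intermediate (not isolated)
20 | (2R,6R,10S)-2,10-dibromo-11,11-dimethyl-7-methylidenespiro[5.5]undecan-3-one | C=C1CC[C@H](Br)C(C)(C)[C@@]12CCC(=O)[C@H](Br)C2 | intermediate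
21 | (2R,3R,6R,10S)-2,10-dibromo-3,11,11-trimethyl-7-methylidenespiro[5.5]undecan-3-ol | C=C1CC[C@H](Br)C(C)(C)[C@@]12CC[C@@](C)(O)[C@H](Br)C2 | target

**Step count and risks**
Total step count: 12. Longest linear sequence: 11 (steps 1–5 and 7–12; step 6 is a one-step branch).

Step 9 (proposed new method) is the most likely to fail. The transient vinyl ketone may oligomerize, the hindered enol ether may lose its silyl group before the congested C5–C6 bond closes, or facial selectivity at C6 may erode. The fallback uses a known double Michael annulation and sets out from 8 and 9. The lithium enolate of 9 is added to acrolein to give tert-butyl 3-hydroxypent-4-enoate F1, and Dess–Martin oxidation gives the Nazarov-type reagent tert-butyl 3-oxopent-4-enoate F2. Cs2CO3 in MeCN then joins F2 to 8: the β-keto ester carbon adds to the methylidene carbon, and the ring A enolate so formed closes C5–C6 onto the vinyl ketone, under the same facial control. It comes back to the route at 15.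

Step 10 may fail through loss of chemoselectivity or reactivity: the titanium methylidene may be quenched by the enol, may attack the ring B carbonyl, or may react too slowly at the congested C7 ketone. The fallback is a Peterson olefination from 15. Me3SiCH2Li (2.5 equiv) with CeCl3 in THF at −78 °C is used; the first equivalent forms the ring B enolate, which protects the β-keto ester. Addition at C7 gives tert-butyl (10S)-10-bromo-3,7-dihydroxy-11,11-dimethyl-7-[(trimethylsilyl)methyl]spiro[5.5]undec-2-ene-2-carboxylate F3, and aqueous HF in MeCN eliminates the β-hydroxysilane. It comes back at 16.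

Step 11 may fail through acid-promoted migration of the C7 exocyclic double bond, bromination of that alkene, or incomplete equilibration at C2. The fallback postpones methylenation and sets out from 15, which has no alkene. NBS gives tert-butyl (6S,10S)-2,10-dibromo-11,11-dimethyl-3,7-dioxospiro[5.5]undecane-2-carboxylate F4. CF3CO2H gives the acid (6S,10S)-2,10-dibromo-11,11-dimethyl-3,7-dioxospiro[5.5]undecane-2-carboxylic acid F5, which decarboxylates to (2R,6S,10S)-2,10-dibromo-11,11-dimethylspiro[5.5]undecane-3,7-dione F6. MeAl(OAr)2 and MeMgBr then add methyl to the less hindered, bromide-activated C3 ketone to give (2R,3R,6S,10S)-2,10-dibromo-3-hydroxy-3,11,11-trimethylspiro[5.5]undecan-7-one F7. Methylenation of C7 with Cp2Ti(μ-CH2)(μ-Cl)AlMe2 comes back at 21.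

Further compounds
F1 | step 9 | tert-butyl 3-hydroxypent-4-enoate (racemic) | C=CC(O)CC(=O)OC(C)(C)C
F2 | step 9 | tert-butyl 3-oxopent-4-enoate | C=CC(=O)CC(=O)OC(C)(C)C
F3 | step 10 | tert-butyl (10S)-10-bromo-3,7-dihydroxy-11,11-dimethyl-7-[(trimethylsilyl)methyl]spiro[5.5]undec-2-ene-2-carboxylate (spiro centre as in 15, C7 unspecified) | C[Si](C)(C)CC1(O)CC[C@H](Br)C(C)(C)[C@@]12CCC(O)=C(C(=O)OC(C)(C)C)C2
F4 | step 11 | tert-butyl (6S,10S)-2,10-dibromo-11,11-dimethyl-3,7-dioxospiro[5.5]undecane-2-carboxylate (C2 epimers) | O=C1CC[C@H](Br)C(C)(C)[C@@]12CCC(=O)C(Br)(C(=O)OC(C)(C)C)C2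
F5 | step 11 | (6S,10S)-2,10-dibromo-11,11-dimethyl-3,7-dioxospiro[5.5]undecane-2-carboxylic acid (C2 epimers) | O=C1CC[C@H](Br)C(C)(C)[C@@]12CCC(=O)C(Br)(C(=O)O)C2
F6 | step 11 | (2R,6S,10S)-2,10-dibromo-11,11-dimethylspiro[5.5]undecane-3,7-dione | O=C1CC[C@H](Br)C(C)(C)[C@@]12CCC(=O)[C@H](Br)C2
F7 | step 11 | (2R,3R,6S,10S)-2,10-dibromo-3-hydroxy-3,11,11-trimethylspiro[5.5]undecan-7-one | O=C1CC[C@H](Br)C(C)(C)[C@@]12CC[C@@](C)(O)[C@H](Br)C2
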